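**Retrosynthetic overview**

1. Feature: the single benzene ring, numbered C1 (carbon bearing CH2SO2CH3), C2 (Br), C3 and C4 (OH), C5 and C6 (Br). Its C1–C2–C3–C4 edge reads carbon arm, Br, O, O, so C1 and C2 map onto the ester and bromine carbons of methyl 3-bromopropiolate, C3–C6 map onto furan C2–C5 of 3-methoxyfuran, and the C3 hydroxyl oxygen is the furan ring oxygen.
2. Target ⇒ C5/C6 dibromination of the catechol sulfone ⇒ O-demethylation ⇒ sulfinate alkylation by the benzylic bromide ⇒ benzylic alcohol ⇒ methyl 2-bromo-3-hydroxy-4-methoxybenzoate.
3. That benzoate ⇒ [4+2] cycloaddition of 3-methoxyfuran with methyl 3-bromopropiolate (new bonds C2–C3 and C1–C6), then acid opening of the oxygen bridge.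
4. 3-Methoxyfuran ⇒ 3-bromofuran; the bromopropiolate ⇒ methyl propiolate.
5. Ring order: the benzene ring is the only ring and is built in the key step; all later steps adjust substituents.

Key step: step 3

Remark: the target is achiral, so no stereocontrol is needed. The bridged cycloadduct of the key step is racemic and loses both stereocentres on aromatisation.

**Route**

Step 1
Reactants: 1 3-bromofuran
Product: 2 3-methoxyfuran
Conditions: NaOMe (3 equiv), CuBr (10 mol %), MeOH, 100 °C, sealed tube; pentane extraction, distillation
Reagents that add atoms: sodium methoxide, C[O-].[Na+]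
Why: Copper-catalysed Ullmann-type methoxylation of a heteroaryl bromide is established for 3-halofurans and 3-halothiophenes, and the volatile ether should be separable by distillation.

Step 2
Reactants: 3 methyl propiolate
Product: 4 methyl 3-bromopropiolate
Conditions: NBS (1.1 equiv), AgNO3 (10 mol %), acetone, rt
Reagents that add atoms: N-bromosuccinimide, O=C1CCC(=O)N1Br
Why: Silver-catalysed electrophilic bromination of a terminal alkyne, through a catalytic silver acetylide that is brominated by NBS, is the standard preparation of 3-bromopropiolates.

Step 3
Reactants: 2 3-methoxyfuran; 4 methyl 3-bromopropiolate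
Product: 6 methyl 2-bromo-3-hydroxy-4-methoxybenzoate, via oxanorbornadiene cycloadduct 5 (not isolated)
Conditions: PhMe, rt to 40 °C; then BF3·OEt2 (20 mol %), −40 to 0 °C, one pot, anhydrous
Reagents that add atoms: none
Why: The electron-rich furan diene adds the electron-poor bromoalkynoate in an asynchronous normal-demand [4+2] cycloaddition in which furan C2, the β-carbon of the enol ether, bonds to the bromine-bearing β-carbon of the propiolate and furan C5 bonds to the ester-bearing carbon, giving racemic 5. BF3 then coordinates the bridging oxygen and the bridgehead C–O bond at the future C6 ionises, because that allyl cation ends on the methoxy-bearing C4 as an oxocarbenium ion; loss of the proton from the other bridgehead, which keeps the oxygen, aromatises the ring to the phenol with OH at C3. The closest known reaction types are the thermal Diels–Alder reaction of furans with 3-bromopropiolates and the acid-promoted isomerisation of 7-oxanorbornadienes to phenols. The six-membered carbocycle, the only ring closed, is formed by intermolecular [4+2] cycloaddition that makes the C2–C3 and C1–C6 bonds together. The two bridgehead stereocentres of 5 are necessarily cis, arise as a racemate and are erased on aromatisation, so none needs control. Regioselectivity is needed in both the cycloaddition and the bridge opening, and the 3-methoxy group secures each by making furan C2 the most nucleophilic diene terminus and by stabilising only one of the two possible cations, while anhydrous conditions keep the enol ether from hydrolysing.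

Step 4
Reactants: 6 methyl 2-bromo-3-hydroxy-4-methoxybenzoate
Product: 7 2-bromo-3-(hydroxymethyl)-6-methoxyphenol
Conditions: i-Bu2AlH (4 equiv), CH2Cl2, −78 to 0 °C; aq. potassium sodium tartrate (KNaC4H4O6)
Reagents that add atoms: none
Why: Hydride reduction of an aryl ester to the benzylic alcohol with i-Bu2AlH should proceed after one equivalent is consumed by the phenol, and the aryl bromide and methyl ether are inert at low temperature.

Step 5
Reactants: 7 2-bromo-3-(hydroxymethyl)-6-methoxyphenol
Product: 8 2-bromo-3-(bromomethyl)-6-methoxyphenol
Conditions: PBr3 (0.5 equiv), CH2Cl2, 0 °C; aqueous work-up, used crude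
Reagents that add atoms: phosphorus tribromide, BrP(Br)Br
Why: PBr3 converts the primary benzylic alcohol, activated by the para-methoxy group, into the bromide by bromide displacement of the alkyl phosphite, whereas any aryl phosphite formed at the hindered phenol should hydrolyse back on work-up.

Step 6
Reactants: 8 2-bromo-3-(bromomethyl)-6-methoxyphenol
Product: 9 2-bromo-6-methoxy-3-[(methylsulfonyl)methyl]phenol
Conditions: CH3SO2Na (1.5 equiv), DMF, rt to 50 °C
Reagents that add atoms: sodium methanesulfinate, CS(=O)[O-].[Na+]
Why: SN2 alkylation of the ambident sulfinate anion at sulfur by a benzylic bromide in a dipolar aprotic solvent is the standard sulfone synthesis, and the sulfinate is too weakly basic to ionise the phenol.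

Step 7
Reactants: 9 2-bromo-6-methoxy-3-[(methylsulfonyl)methyl]phenol
Product: 10 3-bromo-4-[(methylsulfonyl)methyl]benzene-1,2-diol
Conditions: BBr3 (3.5 equiv), CH2Cl2, −78 °C to rt; then H2O
Reagents that add atoms: none
Why: BBr3 cleavage of an aryl methyl ether (boron–oxygen complexation, then bromide attack at the methyl group) tolerates the sulfone and the aryl bromide, and the excess covers coordination to the sulfone and the phenol.

Step 8
Reactants: 10 3-bromo-4-[(methylsulfonyl)methyl]benzene-1,2-diol
Product: 11 3,4,6-tribromo-5-[(methylsulfonyl)methyl]benzene-1,2-diol (target)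
Conditions: Br2 (2.3 equiv), AcOH, rt to 50 °C, dark; aq. NaHSO3
Reagents that add atoms: bromine, BrBr
Why: Electrophilic aromatic bromination of a catechol fills the only two free positions, C6 (para to the C3 hydroxyl) and C5 (ortho to the C4 hydroxyl), as in the exhaustive bromination of catechol to tetrabromocatechol, so a single product is expected.

**Compound list**

1 | 3-bromofuran | Brc1ccoc1 | starting material
2 | 3-methoxyfuran | COc1ccoc1 | intermediate
3 | methyl propiolate | COC(=O)C#C | starting material
4 | methyl 3-bromopropiolate | COC(=O)C#CBr | intermediate
5 | racemic methyl 3-bromo-5-methoxy-7-oxabicyclo[2.2.1]hepta-2,5-diene-2-carboxylate (bridgehead hydrogens cis; one enantiomer drawn) | COC(=O)C1=C(Br)[C@@H]2O[C@H]1C=C2OC | intermediate (not isolated)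
6 | methyl 2-bromo-3-hydroxy-4-methoxybenzoate | COC(=O)c1ccc(OC)c(O)c1Br | intermediate
7 | 2-bromo-3-(hydroxymethyl)-6-methoxyphenol | OCc1ccc(OC)c(O)c1Br | intermediate
8 | 2-bromo-3-(bromomethyl)-6-methoxyphenol | BrCc1ccc(OC)c(O)c1Br | intermediate
9 | 2-bromo-6-methoxy-3-[(methylsulfonyl)methyl]phenol | CS(=O)(=O)Cc1ccc(OC)c(O)c1Br | intermediate
10 | 3-bromo-4-[(methylsulfonyl)methyl]benzene-1,2-diol | CS(=O)(=O)Cc1ccc(O)c(O)c1Br | intermediate
11 | 3,4,6-tribromo-5-[(methylsulfonyl)methyl]benzene-1,2-diol | CS(=O)(=O)Cc1c(Br)c(O)c(O)c(Br)c1Br | target

**Step count**

Total steps: 8. Longest linear sequence: 7 (steps 1, 3, 4, 5, 6, 7, 8); step 2 is a one-step side branch that joins at step 3.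

**Steps most likely to fail**

Step 3. The furan C2 may add to the β-carbon of the bromoalkyne and expel bromide (addition–elimination) instead of closing the second bond. The enol ether may also be lost by hydrolysis or cycloreversion before the bridge opens. The fallback sets out from 3-methoxyfuran 2 and methyl propiolate 3, which carries no vinylic leaving group. Cycloaddition in PhMe at 60–80 °C should give racemic methyl 5-methoxy-7-oxabicyclo[2.2.1]hepta-2,5-diene-2-carboxylate F1, which is not isolated. Opening with catalytic BF3·OEt2 by the same methoxy-directed ionisation should give methyl 3-hydroxy-4-methoxybenzoate F2. Amine-directed ortho-bromination of this phenol (NBS, catalytic i-Pr2NH, CH2Cl2, 0 °C) should place bromine at C2, the only free position ortho to the hydroxyl and the position at which the corresponding aldehyde is known to brominate. This returns to the route at compound 6.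

Step 5. The benzylic bromide may alkylate the electron-rich ring of a second molecule and oligomerise, and the free phenol may be phosphitylated. The fallback sets out from compound 7 and masks the phenol first. Selective O-methylation (MeI, K2CO3, acetone) should give (2-bromo-3,4-dimethoxyphenyl)methanol F3. PBr3 in CH2Cl2 should then give the well-behaved 2-bromo-1-(bromomethyl)-3,4-dimethoxybenzene F4. Displacement with CH3SO2Na in DMF should give 2-bromo-3,4-dimethoxy-1-[(methylsulfonyl)methyl]benzene F5. Double demethylation with excess BBr3 in CH2Cl2 returns to the route at compound 10.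

Step 8. Bromine may oxidise the free catechol to the ortho-quinone in competition with substitution, or the second bromination may stall. The fallback sets out from compound 9 and brominates before the second hydroxyl is unmasked. Br2 (2.3 equiv) in AcOH with NaOAc, and a trace of Fe powder if the second substitution is slow, should give 2,4,5-tribromo-6-methoxy-3-[(methylsulfonyl)methyl]phenol F6. BBr3 demethylation in CH2Cl2 then returns to the route at the target, compound 11.

**Further compounds**

F1 | step 3 | racemic methyl 5-methoxy-7-oxabicyclo[2.2.1]hepta-2,5-diene-2-carboxylate (one enantiomer drawn) | COC(=O)C1=C[C@@H]2O[C@H]1C=C2OC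
F2 | step 3 | methyl 3-hydroxy-4-methoxybenzoate | COC(=O)c1ccc(OC)c(O)c1
F3 | step 5 | (2-bromo-3,4-dimethoxyphenyl)methanol | OCc1ccc(OC)c(OC)c1Br
F4 | step 5 | 2-bromo-1-(bromomethyl)-3,4-dimethoxybenzene | BrCc1ccc(OC)c(OC)c1Br
F5 | step 5 | 2-bromo-3,4-dimethoxy-1-[(methylsulfonyl)methyl]benzene | CS(=O)(=O)Cc1ccc(OC)c(OC)c1Br
F6 | step 8 | 2,4,5-tribromo-6-methoxy-3-[(methylsulfonyl)methyl]phenol | CS(=O)(=O)Cc1c(Br)c(Br)c(OC)c(O)c1Br
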